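all flasks: Q 0.0137 M
- theta: D 0.018 M; run made earlier
- eta: D 0.029 M; run made earlier
- flask: D 0.013 M; time 15 d

- theta (time / d: L / %, D / %): 0.333: 16.2, 80.8; 1.04: 20.0, 67.5; 3.00: 17.8, 50.1; 10.0: 11.6, 43.9
- eta (time / d: L / %, D / %): 0.333: 13.7, 82.9; 1.04: 16.8, 73.1; 3.00: 14.5, 64.2; 10.0: 8.0, 59.9

(readings scatter by 1 percentage point)

- when, up to 15 d, the flask holds most L
- the amount of L, in percent of the D charged, at that time
- the first time at which L reaches 6.3%, in the same percent, in d

- the numbers in the tables scatter with a standard deviation of 1 percentage point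
- candidate steps: D + Q -> L + X; Q + L -> E + X; Q + E <-> G + X; Q <-> Z; L <-> J

Late in the theta run, between 3.00 d and 10.0 d, D decayed at 0.0189 d⁻¹ while L decayed at 0.0612 d⁻¹, faster, so I took L to be leaving by L <-> J as well as through Q. That was the bottom rung of my ladder. On the top rung, up to the first reading, theta's D fell at a pseudo-first-order 0.640 d⁻¹, far above its late rate. Between them, both runs read their highest L at 1.04 d.

Dividing the rate of L by that of D removes time: d[L]/d[D] = −1 + κ[L]/[D]. With x the fraction of D left, this integrates to L = (x − x^κ)/(κ − 1) of the D charged. Interpolating this form between κ of 2 and 3 to meet theta's reading at 1.04 d, I got 2.54, a lumped selectivity factor: the loss of L per L against the loss of D per D. It puts the peak at x = 54.6%, with L = x/κ = 21.5%, so long as Q lasts.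

Reaching that x takes one Q per D lost and one more per L that goes on to E. As a rough count, which takes each L passed on as going to E and leaves Q <-> Z out, that comes to 0.658 of the Q charge in the flask, against 1.47 in eta, whose highest reading was 16.8%. So I expected the flask to reach about 21.5%.

The forecast said 1.3 d, 21.5% and 0.1 d, the last because “L reaches 6.3% on the initial slope”. The flask gives 1.32 d, 21.1% and 0.0645 d.

    D + Q → L + X (k = 0.00110 M⁻¹ s⁻¹)
    Q + L → E + X (k = 0.00150 M⁻¹ s⁻¹)
    Q + E ⇌ G + X (K = 2.30, k = 2.10 × 10⁻⁴ M⁻¹ s⁻¹)
    Q ⇌ Z (K = 1.60, k = 6.10 × 10⁻⁵ s⁻¹)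
    L ⇌ J (K = 3.10, k = 4.70 × 10⁻⁶ s⁻¹)

At its best time the flask held D 59.9%, and the closed form at that D returns L 21.2%, against 21.1%. For the neighbouring flask, charged with 0.022 M of D and the same Q, the same rough count comes to 1.11 of its Q charge for the same peak, more than was charged, but that count bills Q for L that goes to J, which takes none. Its highest L is 18.6%, which is 2.9 percentage points under 21.5%, and at 15.0 d it holds D 50.8% and Q 0.0431% of its own charge.

The numbers in the tables were generated by integration with made-up constants; scatter was added.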